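## The problem

Locants C1–C19 are those of the target throughout: C1 acetal carbon, O2, C3=C4 enol ether, C4a/C11a ring fusion, C5–C11 the rest of ring A, C12–C15 the side chain, C18 the methyl on C7, C19 the methylene on C11.

The target is a trans-fused cyclonona[c]pyran. A nine-membered carbocycle (ring A) shares the C4a–C11a bond with a dihydropyran (ring B) that carries an acetoxy acetal at C1 and an enol ether C3=C4. The side chain leaves C4 through the carbinol C12 and ends in an E 2-methyl enoate. Six stereocentres must be set: C1, C4a, C11a, C12, and the epoxide carbons C7 and C8 (cis-epoxide, from a Z alkene). C4a and C11a are neighbours and can control each other, and the ring fusion can control C1. C12 and the epoxide are too remote or too flexibly connected for substrate control and need reagent control. The molecule tolerates little: the C1 acylal and the C12 acetate flank an enol ether and ionise under acid, and the trisubstituted epoxide opens under acid. The C11=C19 bond lies β,γ to C1, so any C1 carbonyl precursor can epimerise at C11a or slip into conjugation under base, and the enoate restricts hydrides and hard nucleophiles. Ring A is the feature that makes a short entry possible. C7 (methyl C18, Z C7=C8) and C11 (methylene C19) are the two methyl-bearing carbons of the head-to-tail isoprene dimer. The one additional ring carbon, C11a, sits between C11 and C4a, exactly where a carbene carbon ends up when a cyclooctene is enlarged through a dibromocyclopropane.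

## Retrosynthesis

**C12–OAc.** The C12 acetate of 31 is cut to alcohol 30 and then to silyl ether 29. A free O12 would lactonise onto C1 during ring B closure, and an acetate would be lost by β-elimination once the C3 aldehyde enolises. A silyl ether avoids both. The forward steps are a buffered desilylation and a basic acetylation.

**C1 acylal.** The C1–H/C1–OAc pair of 29 is traced to the lactone carbonyl of enol δ-lactone 27, through aluminium hemiacetal 28. The neighbouring cut, a 1,5-dialdehyde closing to a lactol, leaves open which aldehyde becomes the enol ether and exposes a β,γ-unsaturated aldehyde. With C1 as a carboxyl carbon only C3 can become the enol carbon. The forward step needs hydride to choose the lactone over the enoate, to enter from the face that gives 1R, and the intermediate to be acetylated before it opens.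

**O2–C1 (ring B).** Cutting the enol ester bond of 27 gives formyl acid 25, freed from allyl ester 24. Ring B is then closed by O-acylation, a reaction of the formyl acid/enol lactone type, and the transient C4 centre vanishes. The allyl ester is the only ester that can be removed beside the methyl enoate without acid or base.

**Epoxide.** The C7–O and C8–O bonds are cut to the Z alkene of diol 21. The timing is dictated by the neighbours: after the Lewis acid of the aldol step, before any aldehyde or enol ether exists. The forward reaction needs a reagent that selects the trisubstituted alkene and its face.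

**C3–O.** The primary alcohol of 21 (C3–OH, C4–H) is traced to the C3=C4 methylene of allylic alcohol 18. A simple hydroboration cannot tell C3=C4 from C11=C19; delivery of a silane from O12 can.

**C12–C13.** Cutting this bond of 18 gives enal 15 and silyl dienolate 17, made from methyl tiglate 16. One vinylogous aldol step brings the whole side chain with its E enoate and sets C12 by catalyst control. The alternative, allylation followed by metathesis, risks ring closure onto C11=C19.

**C4a–C4 and C11a–H.** Enal 15 comes from acetal 14 and that from sultam imide 13. Cutting C4a–C4 of 13 gives N-enoyl sultam 9 and the cuprate 11 derived from bromo acetal 10, an α-acrolein anion equivalent. The cut removes both ring-fusion stereocentres at once; the forward step must set C4a by the auxiliary 7 and C11a by protonation of enolate 12.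

**C11a–C1.** The acyl group of 9 is taken off to acid 6 and, through dienyllithium 5, to vinyl bromide 4. The bromine of 4 marks exactly the carbon that needs C1.

**C4a–C11 (key).** Reconnecting C4a to C11 in 4 and returning HBr gives dibromocyclopropane 3. This turns the nine-membered ring into an eight-membered one and avoids any end-to-end closure. The forward reaction must open the cyclopropane and lose a methyl proton.

**Cyclopropane.** Removal of the carbene carbon from 3 gives the isoprene dimer 1 and bromoform 2, both commodity chemicals.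

## Roads not taken

Alternative 1: Ring B is cut across C4a–C11a and O2–C1, and the forward step is a copper-bis(oxazoline)-catalysed inverse-demand oxa-Diels–Alder reaction of a 2-formyl acrylate-type heterodiene with an E enol ether. It gives the 1-methoxy dihydropyran ester A1.
- Merits: three stereocentres (C1, C4a, C11a) and the whole of ring B arise in one catalytic asymmetric step. The C4 ester makes the enol ether a robust vinylogous carbonate. In absolute stereocontrol this road is better than the chosen plan, which needs a stoichiometric auxiliary.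
- Weak points: the nine-membered ring is still open in A1 and must be closed late between two functionalised arms, the hardest ring size to close. The C11 methylene is still a masked ketone. The 1-methoxy group must be exchanged for acetoxy by acid at a stage where epoxide and allylic acetate would not survive.
- Comparison: the chosen plan sets against this a ring A that is complete after two steps, at the price of building ring B on a flexible ring.

Alternative 2: Ring A is cut at C10–C11 and closed by an intramolecular B-alkyl Suzuki coupling (9-BBN hydroboration of a terminal alkene, then coupling with a 1,1-disubstituted iodoalkene). The product is the bicyclic ester A2.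
- Merits: the exocyclic methylene arises directly from the iodoalkene. The ring-fusion centres are set earlier on a six-membered ring, where two carbon branches are introduced trans with confidence. In this respect it is better than the chosen plan, whose C11a is set by a protonation.
- Weak points: a nine-membered ring is closed by a bimetallic coupling against transannular strain and needs high dilution, with protodeboronation and β-hydride elimination as competitors. The hydroboration must choose the terminal alkene beside the Z trisubstituted one and the enol ether. The open-chain precursor is long, and the 1-methoxy exchange problem remains.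
- Comparison: the chosen plan never has to close ring A and reaches it from two commodity chemicals.

Alternative 3: C4a–C11a is formed and a C3–C19 bond broken in an anionic oxy-Cope contraction of an eleven-membered trienol; the C3 enolate is trapped to give enol acetate A3.
- Merits: the chair transition state sets C4a and C11a trans by a pericyclic mechanism, and C3 arrives at the right oxidation level. This is the best answer to the stereocentre pair where the chosen plan is weakest.
- Weak points: the eleven-membered trienol with defined alkene geometries and carbinol configuration is itself a macrocycle problem. The potassium alkoxide conditions meet an enoate with acidic γ-hydrogens and a silyloxy group β to the new enolate. O- against C-acylation must be controlled. Turning A3 into the cyclic acetoxy acetal again needs acid.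
- Comparison: the chosen plan carries no sensitive group through its key step and has the shorter path to ring A, but it pays with an auxiliary and a less certain C11a.

Key step: step 2

**Remarks on the chemistry (assumptions)**
- Systematic names of monocyclic intermediates use their own ring numbering; C-locants in the text are target locants.
- The sense of induction of sultam 7 in step 5 is assumed to follow the chelate model for α,β-disubstituted N-enoyl sultams. If it is opposite, the (1R)-enantiomer of 7 is used and nothing else changes.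
- In step 8 the (R)-tryptophan-derived boron catalyst is assumed to shield the Re face of the enal, as it does for aromatic and unsaturated aldehydes. Otherwise its enantiomer is used.
- Technical 1 contains some 1,6-dimethyl isomer; it is assumed to be removed by fractional distillation before step 1.

## Route

Step 1
Reactants: 1 (1Z,5Z)-1,5-dimethylcycloocta-1,5-diene; 2 bromoform
Product: 3 rac-(1R,4Z,8S)-9,9-dibromo-1,5-dimethylbicyclo[6.1.0]non-4-ene
Conditions: KOtBu, pentane, −10 → 0 °C, 1 in excess
Reagents that add atoms: none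
Why: Dibromocarbene [2+1] cycloaddition is stereospecifically syn, so the Z alkene gives the cis-fused cyclopropane; the two alkenes of 1 are equivalent and an excess of 1 keeps the bis-adduct low. The two stereocentres form as a racemate and are destroyed in step 2.

Step 2
Reactants: 3 rac-(1R,4Z,8S)-9,9-dibromo-1,5-dimethylbicyclo[6.1.0]non-4-ene
Product: 4 (1Z,6Z)-2-bromo-7-methyl-3-methylidenecyclonona-1,6-diene
Conditions: AgBF4 (1.2 equiv), 2,6-di-tert-butylpyridine (1.5 equiv), CH2Cl2, 0 °C → rt, dark
Reagents that add atoms: none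
Why: Silver-assisted loss of one bromide is concerted with disrotatory two-electron electrocyclic opening of the cyclopropane, the known route from gem-dibromocyclopropanes to 2-bromoallyl cations and 2-bromo-1,3-dienes. The bond that breaks is the fusion bond C4a–C11, so ring A is closed by ring expansion of the eight-membered ring and not by an end-to-end cyclisation, which avoids the entropy and transannular strain of a direct nine-ring closure. The cation is spread over C11 (tertiary) and C4a (secondary), and the base removes a proton next to the tertiary terminus. The rotating methyl group aligns a C–H bond with the allyl π system more easily than the ring CH2 at C10 can, which together with the hindered base should favour the exocyclic C11=C19 bond. No stereocentre is formed and both stereocentres of 3 disappear, so racemic 3 suffices. The bromide anti to the ring should leave with outward rotation of the ring bonds, as is usual for bicyclo[6.1.0]nonanes, which puts the ring branches trans across C4a=C11a (1Z); this geometry is not carried into the target because C11a becomes an enolate carbon in step 5. The step needs proton loss to win over capture of the cation, which the BF4 counter-ion, the non-nucleophilic base and the conjugation gained in the bromodiene secure, and it needs the remote Z C7=C8 alkene to stay a spectator, which the low temperature favours.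

Step 3
Reactants: 4 (1Z,6Z)-2-bromo-7-methyl-3-methylidenecyclonona-1,6-diene
Product: 6 (1Z,5Z)-5-methyl-9-methylidenecyclonona-1,5-diene-1-carboxylic acid, via dienyllithium 5 (not isolated)
Conditions: t-BuLi (2.1 equiv), Et2O, −78 °C; CO2 (gas), −78 °C → rt; 1 M HCl
Reagents that add atoms: carbon dioxide O=C=O
Why: Bromine–lithium exchange on a vinyl bromide keeps the alkene geometry at −78 °C and the vinyllithium is carboxylated; no other electrophilic group is present.

Step 4
Reactants: 6 (1Z,5Z)-5-methyl-9-methylidenecyclonona-1,5-diene-1-carboxylic acid; 7 (1S)-(−)-2,10-camphorsultam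
Product: 9 N-[(1Z,5Z)-5-methyl-9-methylidenecyclonona-1,5-diene-1-carbonyl]-(1S)-2,10-camphorsultam, via acyl chloride 8 (not isolated)
Conditions: NaH, THF, 0 °C; (COCl)2, HCONMe2 (cat.), 0 °C; then 7/NaH, toluene–THF, 0 °C → rt
Reagents that add atoms: none
Why: N-Acylation of the sultam sodium salt by an acid chloride is the standard entry to N-enoyl sultams; making the chloride from the sodium carboxylate keeps free HCl away from the strained diene.

Step 5
Reactants: 9 N-[(1Z,5Z)-5-methyl-9-methylidenecyclonona-1,5-diene-1-carbonyl]-(1S)-2,10-camphorsultam; 10 2-bromo-3,3-diethoxyprop-1-ene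
Product: 13 N-[(1R,2S,5Z)-2-(3,3-diethoxyprop-1-en-2-yl)-5-methyl-9-methylidenecyclonon-5-ene-1-carbonyl]-(1S)-2,10-camphorsultam, via cuprate 11 (not isolated), via sultam enolate 12 (not isolated)
Conditions: 10, t-BuLi (2 equiv), Et2O, −78 °C; CuBr·SMe2 (0.5 equiv per lithium), −50 °C; then 9, THF, −78 → −40 °C; sat. aq. NH4Cl, −78 °C
Reagents that add atoms: none
Why: 1,4-Addition of a lithium diorganocuprate to an α,β-disubstituted N-enoyl camphorsultam followed by enolate protonation is a known auxiliary-controlled way to set Cβ and Cα together, and the alkenyl group is the established α-acrolein anion equivalent. The sultam screens one face of the enoyl unit so that C4 adds to C4a (4aS); the proton then enters enolate 12 on the face the auxiliary leaves open, giving 11aR with C1 and C4 trans. The strained in-ring E alkene makes the otherwise sluggish trisubstituted acceptor reactive.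

Step 6
Reactants: 13 N-[(1R,2S,5Z)-2-(3,3-diethoxyprop-1-en-2-yl)-5-methyl-9-methylidenecyclonon-5-ene-1-carbonyl]-(1S)-2,10-camphorsultam
Product: 15 prop-2-en-1-yl (1R,2S,5Z)-5-methyl-9-methylidene-2-(3-oxoprop-1-en-2-yl)cyclonon-5-ene-1-carboxylate, via acetal ester 14 (not isolated)
Conditions: allyl alcohol, EtMgBr, THF, 0 °C → rt; then 1 M aq. oxalic acid, THF, rt
Reagents that add atoms: allyl alcohol C=CCO; water O
Why: Alcoholysis of the N-acyl sultam by a weakly basic magnesium alkoxide releases the recoverable auxiliary without touching the C11a–H next to the exocyclic alkene, and dilute acid hydrolyses the acrolein acetal in the same operation. The allyl ester can later be removed under neutral conditions beside the methyl ester.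

Step 7
Reactants: 16 methyl (2E)-2-methylbut-2-enoate (methyl tiglate)
Product: 17 tert-butyl{[(1Z)-1-methoxy-2-methylbuta-1,3-dien-1-yl]oxy}dimethylsilane
Conditions: LiN(iPr)2, THF, −78 °C; then tBuMe2SiCl, DMPU, −78 °C → rt
Reagents that add atoms: tert-butyldimethylsilyl chloride CC(C)(C)[Si](C)(C)Cl
Why: γ-Deprotonation of the tiglate and O-silylation give the silyl dienolate used in vinylogous Mukaiyama aldol reactions; its C1=C2 geometry has no stereochemical consequence.

Step 8
Reactants: 15 prop-2-en-1-yl (1R,2S,5Z)-5-methyl-9-methylidene-2-(3-oxoprop-1-en-2-yl)cyclonon-5-ene-1-carboxylate; 17 tert-butyl{[(1Z)-1-methoxy-2-methylbuta-1,3-dien-1-yl]oxy}dimethylsilane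
Product: 18 prop-2-en-1-yl (1R,2S,5Z)-2-[(3S,5E)-3-hydroxy-7-methoxy-6-methyl-7-oxohepta-1,5-dien-2-yl]-5-methyl-9-methylidenecyclonon-5-ene-1-carboxylate
Conditions: (4R)-4-(1H-indol-3-ylmethyl)-2-phenyl-3-(4-methylphenylsulfonyl)-1,3,2-oxazaborolidin-5-one (30 mol%), iPrOH, EtCN, −78 °C
Reagents that add atoms: none
Why: In this catalytic enantioselective vinylogous Mukaiyama aldol reaction the dienolate attacks through its γ-carbon and the E enoate is regenerated, so C12–C13 and the whole side chain arrive in one step. C12 (S) is set by the chiral boron Lewis acid, which leaves the Si face of the enal open; the nearest stereocentre C4a is separated from C12 by the sp2 carbon C4 and should bias the addition little.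

Step 9
Reactants: 18 prop-2-en-1-yl (1R,2S,5Z)-2-[(3S,5E)-3-hydroxy-7-methoxy-6-methyl-7-oxohepta-1,5-dien-2-yl]-5-methyl-9-methylidenecyclonon-5-ene-1-carboxylate
Product: 21 prop-2-en-1-yl (1R,2R,5Z)-2-[(3S,5E)-1,3-dihydroxy-7-methoxy-6-methyl-7-oxohept-5-en-2-yl]-5-methyl-9-methylidenecyclonon-5-ene-1-carboxylate (epimers at C4), via silyl ether 19 (not isolated), via oxasilolane 20 (not isolated)
Conditions: (HMe2Si)2NH, neat, rt, then evaporation; Pt2[(CH2=CHSiMe2)2O]3 (0.5 mol%), toluene, rt → 50 °C; then KF, KHCO3, 30% H2O2, THF/MeOH, rt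
Reagents that add atoms: hydrogen peroxide OO
Why: Intramolecular hydrosilylation of an allylic alcohol followed by Tamao–Fleming oxidation delivers the Si–H tethered to O12 in 5-endo fashion to the terminal carbon C3 only, which distinguishes C3=C4 from the equally substituted C11=C19. The new centre C4 forms as a mixture and is removed again in step 14.

Step 10
Reactants: 21 prop-2-en-1-yl (1R,2R,5Z)-2-[(3S,5E)-1,3-dihydroxy-7-methoxy-6-methyl-7-oxohept-5-en-2-yl]-5-methyl-9-methylidenecyclonon-5-ene-1-carboxylate (epimers at C4)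
Product: 22 prop-2-en-1-yl (1S,4R,5R,9R)-4-[(3S,5E)-1,3-dihydroxy-7-methoxy-6-methyl-7-oxohept-5-en-2-yl]-1-methyl-6-methylidene-10-oxabicyclo[7.1.0]decane-5-carboxylate
Conditions: 1,2:4,5-di-O-isopropylidene-β-D-erythro-2,3-hexodiulo-2,6-pyranose (30 mol%), KHSO5 (as 2KHSO5·KHSO4·K2SO4), K2CO3, Bu4NHSO4 (cat.), MeCN/CH2(OMe)2/aq. buffer pH 10.5, 0 °C
Reagents that add atoms: potassium peroxymonosulfate [K+].[O-]S(=O)(=O)OO
Why: In the Shi epoxidation the electrophilic dioxirane takes the trisubstituted C7=C8 in preference to the 1,1-disubstituted, monosubstituted and electron-poor alkenes. The face is chosen by the chiral ketone, which for cis-trisubstituted ring alkenes of the 1-substituted cycloalkene type gives the (7S,8R) sense needed here. Placed here, the epoxide never meets the Lewis acid of step 8 and is formed before any aldehyde or enol ether exists.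

Step 11
Reactants: 22 prop-2-en-1-yl (1S,4R,5R,9R)-4-[(3S,5E)-1,3-dihydroxy-7-methoxy-6-methyl-7-oxohept-5-en-2-yl]-1-methyl-6-methylidene-10-oxabicyclo[7.1.0]decane-5-carboxylate
Product: 23 prop-2-en-1-yl (1S,4R,5R,9R)-4-[(3S,5E)-3-hydroxy-7-methoxy-6-methyl-1,7-dioxohept-5-en-2-yl]-1-methyl-6-methylidene-10-oxabicyclo[7.1.0]decane-5-carboxylate
Conditions: 2,2,6,6-tetramethylpiperidin-1-oxyl (10 mol%), PhI(OAc)2, NaHCO3, CH2Cl2, rt
Reagents that add atoms: none
Why: Oxoammonium oxidation is selective for the primary alcohol over the secondary one and leaves alkenes and the epoxide alone.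

Step 12
Reactants: 23 prop-2-en-1-yl (1S,4R,5R,9R)-4-[(3S,5E)-3-hydroxy-7-methoxy-6-methyl-1,7-dioxohept-5-en-2-yl]-1-methyl-6-methylidene-10-oxabicyclo[7.1.0]decane-5-carboxylate
Product: 24 prop-2-en-1-yl (1S,4R,5R,9R)-4-[(3S,5E)-7-methoxy-6-methyl-1,7-dioxo-3-(triethylsilyloxy)hept-5-en-2-yl]-1-methyl-6-methylidene-10-oxabicyclo[7.1.0]decane-5-carboxylate
Conditions: Et3SiCl, imidazole, CH2Cl2, 0 °C
Reagents that add atoms: chlorotriethylsilane CC[Si](Cl)(CC)CC
Why: Silylation of the secondary alcohol under mildly basic conditions; the silyl ether prevents lactonisation of O12 onto C1 and β-elimination when the aldehyde is enolised in step 14.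

Step 13
Reactants: 24 prop-2-en-1-yl (1S,4R,5R,9R)-4-[(3S,5E)-7-methoxy-6-methyl-1,7-dioxo-3-(triethylsilyloxy)hept-5-en-2-yl]-1-methyl-6-methylidene-10-oxabicyclo[7.1.0]decane-5-carboxylate
Product: 25 (1S,4R,5R,9R)-4-[(3S,5E)-7-methoxy-6-methyl-1,7-dioxo-3-(triethylsilyloxy)hept-5-en-2-yl]-1-methyl-6-methylidene-10-oxabicyclo[7.1.0]decane-5-carboxylic acid
Conditions: Pd(PPh3)4 (5 mol%), PhSO2Na, THF/MeOH, rt; pH 5 phosphate work-up
Reagents that add atoms: none
Why: Palladium-catalysed deallylation (Tsuji–Trost allyl transfer to the sulfinate) frees the acid under neutral conditions; methyl ester, silyl ether, epoxide and aldehyde are inert, and a sulfinate scavenger does not condense with the aldehyde.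

Step 14
Reactants: 25 (1S,4R,5R,9R)-4-[(3S,5E)-7-methoxy-6-methyl-1,7-dioxo-3-(triethylsilyloxy)hept-5-en-2-yl]-1-methyl-6-methylidene-10-oxabicyclo[7.1.0]decane-5-carboxylic acid
Product: 27 methyl (2E,5S)-5-[(4aS,7S,8R,11aR)-7,8-epoxy-7-methyl-11-methylidene-1-oxo-1,4a,5,6,7,8,9,10,11,11a-decahydrocyclonona[c]pyran-4-yl]-2-methyl-5-(triethylsilyloxy)pent-2-enoate, via chloro lactone 26 (not isolated)
Conditions: Me2C=C(Cl)NMe2, CH2Cl2, 0 °C; then Et3N, 0 °C → rt
Reagents that add atoms: none
Why: Enol lactonisation of a 5-oxo acid: the acid chloride made under neutral conditions closes on the aldehyde oxygen to the cyclic pseudo-chloride 26, and triethylamine eliminates HCl across C3–C4, the classical conversion of formyl acids into enol δ-lactones. Ring B closes as a six-membered ring by O2–C1 acylation; because C1 is a carboxyl carbon only C3 can become the enol carbon, and the C4 centre disappears.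

Step 15
Reactants: 27 methyl (2E,5S)-5-[(4aS,7S,8R,11aR)-7,8-epoxy-7-methyl-11-methylidene-1-oxo-1,4a,5,6,7,8,9,10,11,11a-decahydrocyclonona[c]pyran-4-yl]-2-methyl-5-(triethylsilyloxy)pent-2-enoate
Product: 29 methyl (2E,5S)-5-[(1R,4aS,7S,8R,11aR)-1-acetoxy-7,8-epoxy-7-methyl-11-methylidene-1,4a,5,6,7,8,9,10,11,11a-decahydrocyclonona[c]pyran-4-yl]-2-methyl-5-(triethylsilyloxy)pent-2-enoate, via aluminium hemiacetal 28 (not isolated)
Conditions: iBu2AlH (1.1 equiv), CH2Cl2, −78 °C; then pyridine, 4-(dimethylamino)pyridine, Ac2O, −78 → 0 °C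
Reagents that add atoms: acetic anhydride CC(=O)OC(C)=O
Why: Reductive acetylation of a lactone: iBu2AlH adds at −78 °C to the most electrophilic carbonyl, the enol lactone, and the aluminium hemiacetal 28 is acetylated in situ before it can open; the lactol stage corresponds to the known reduction of iridoid enol lactones. Hydride adds axially from the face opposite H-11a, so the acetoxy group becomes equatorial (1R, H-1 trans to H-11a).

Step 16
Reactants: 29 methyl (2E,5S)-5-[(1R,4aS,7S,8R,11aR)-1-acetoxy-7,8-epoxy-7-methyl-11-methylidene-1,4a,5,6,7,8,9,10,11,11a-decahydrocyclonona[c]pyran-4-yl]-2-methyl-5-(triethylsilyloxy)pent-2-enoate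
Product: 30 methyl (2E,5S)-5-[(1R,4aS,7S,8R,11aR)-1-acetoxy-7,8-epoxy-7-methyl-11-methylidene-1,4a,5,6,7,8,9,10,11,11a-decahydrocyclonona[c]pyran-4-yl]-5-hydroxy-2-methylpent-2-enoate
Conditions: Et3N·3HF, THF, 0 °C → rt
Reagents that add atoms: none
Why: Fluoride cleavage of the triethylsilyl ether under nearly neutral conditions; the acylal at C1, the epoxide and the esters should be stable to this reagent at 0 °C.

Step 17
Reactants: 30 methyl (2E,5S)-5-[(1R,4aS,7S,8R,11aR)-1-acetoxy-7,8-epoxy-7-methyl-11-methylidene-1,4a,5,6,7,8,9,10,11,11a-decahydrocyclonona[c]pyran-4-yl]-5-hydroxy-2-methylpent-2-enoate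
Product: 31 methyl (2E,5S)-5-acetoxy-5-[(1R,4aS,7S,8R,11aR)-1-acetoxy-7,8-epoxy-7-methyl-11-methylidene-1,4a,5,6,7,8,9,10,11,11a-decahydrocyclonona[c]pyran-4-yl]-2-methylpent-2-enoate
Conditions: Ac2O, pyridine, 4-(dimethylamino)pyridine (cat.), CH2Cl2, 0 °C
Reagents that add atoms: acetic anhydride CC(=O)OC(C)=O
Why: Acetylation of the secondary allylic alcohol under basic conditions with a nucleophilic pyridine catalyst avoids acid-induced ionisation at C12 or C1 and gives the target.

## Compound list

1 | (1Z,5Z)-1,5-dimethylcycloocta-1,5-diene | C/C1=C/CC/C(C)=C\CC1 | starting material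
2 | bromoform | BrC(Br)Br | starting material
3 | rac-(1R,4Z,8S)-9,9-dibromo-1,5-dimethylbicyclo[6.1.0]non-4-ene (racemic, one enantiomer drawn) | C/C1=C/CC[C@@]2(C)C(Br)(Br)[C@H]2CC1 | intermediate
4 | (1Z,6Z)-2-bromo-7-methyl-3-methylidenecyclonona-1,6-diene | C=C1CC/C=C(/C)CC/C=C1\Br | intermediate
5 | [(1E,6Z)-7-methyl-3-methylidenecyclonona-1,6-dien-2-yl]lithium | C=C1CC/C=C(/C)CC/C=C1\[Li] | intermediate (not isolated)
6 | (1Z,5Z)-5-methyl-9-methylidenecyclonona-1,5-diene-1-carboxylic acid | C=C1CC/C=C(/C)CC/C=C1\C(=O)O | intermediate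
7 | (1S)-(−)-2,10-camphorsultam, (3aS,6R,7aR)-8,8-dimethylhexahydro-3H-3a,6-methano-2,1-benzothiazole 2,2-dioxide | O=S1(=O)C[C@]23CC[C@H](C[C@H]2N1)C3(C)C | starting material
8 | (1Z,5Z)-5-methyl-9-methylidenecyclonona-1,5-diene-1-carbonyl chloride | C=C1CC/C=C(/C)CC/C=C1\C(=O)Cl | intermediate (not isolated)
9 | N-[(1Z,5Z)-5-methyl-9-methylidenecyclonona-1,5-diene-1-carbonyl]-(1S)-2,10-camphorsultam | C=C1CC/C=C(/C)CC/C=C1\C(=O)N1[C@@H]2C[C@H]3CC[C@]2(CS1(=O)=O)C3(C)C | intermediate
10 | 2-bromo-3,3-diethoxyprop-1-ene | C=C(Br)C(OCC)OCC | starting material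
11 | lithium bis(3,3-diethoxyprop-1-en-2-yl)cuprate | [Li+].C=C([Cu-]C(=C)C(OCC)OCC)C(OCC)OCC | intermediate (not isolated)
12 | lithium enolate of 13 (C11a=C1 enolate, 4aS) | C=C1CC/C=C(/C)CC[C@H](C(=C)C(OCC)OCC)C1=C(O[Li])N1[C@@H]2C[C@H]3CC[C@]2(CS1(=O)=O)C3(C)C | intermediate (not isolated)
13 | N-[(1R,2S,5Z)-2-(3,3-diethoxyprop-1-en-2-yl)-5-methyl-9-methylidenecyclonon-5-ene-1-carbonyl]-(1S)-2,10-camphorsultam | C=C1CC/C=C(/C)CC[C@H](C(=C)C(OCC)OCC)[C@H]1C(=O)N1[C@@H]2C[C@H]3CC[C@]2(CS1(=O)=O)C3(C)C | intermediate
14 | prop-2-en-1-yl (1R,2S,5Z)-2-(3,3-diethoxyprop-1-en-2-yl)-5-methyl-9-methylidenecyclonon-5-ene-1-carboxylate | C=C1CC/C=C(/C)CC[C@H](C(=C)C(OCC)OCC)[C@H]1C(=O)OCC=C | intermediate (not isolated)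
15 | prop-2-en-1-yl (1R,2S,5Z)-5-methyl-9-methylidene-2-(3-oxoprop-1-en-2-yl)cyclonon-5-ene-1-carboxylate | C=C1CC/C=C(/C)CC[C@H](C(=C)C=O)[C@H]1C(=O)OCC=C | intermediate
16 | methyl (2E)-2-methylbut-2-enoate (methyl tiglate) | C/C=C(\C)C(=O)OC | starting material
17 | tert-butyl{[(1Z)-1-methoxy-2-methylbuta-1,3-dien-1-yl]oxy}dimethylsilane | C=C/C(C)=C(/OC)O[Si](C)(C)C(C)(C)C | intermediate
18 | prop-2-en-1-yl (1R,2S,5Z)-2-[(3S,5E)-3-hydroxy-7-methoxy-6-methyl-7-oxohepta-1,5-dien-2-yl]-5-methyl-9-methylidenecyclonon-5-ene-1-carboxylate | C=C1CC/C=C(/C)CC[C@H](C(=C)[C@H](C/C=C(\C)C(=O)OC)O)[C@H]1C(=O)OCC=C | intermediate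
19 | prop-2-en-1-yl (1R,2S,5Z)-2-[(3S,5E)-3-(dimethylsilyloxy)-7-methoxy-6-methyl-7-oxohepta-1,5-dien-2-yl]-5-methyl-9-methylidenecyclonon-5-ene-1-carboxylate | C=C1CC/C=C(/C)CC[C@H](C(=C)[C@H](C/C=C(\C)C(=O)OC)O[SiH](C)C)[C@H]1C(=O)OCC=C | intermediate (not isolated)
20 | prop-2-en-1-yl (1R,2S,5Z)-2-{(5S)-5-[(2E)-4-methoxy-3-methyl-4-oxobut-2-en-1-yl]-2,2-dimethyl-1,2-oxasilolan-4-yl}-5-methyl-9-methylidenecyclonon-5-ene-1-carboxylate (epimers at oxasilolane C4) | C=C1CC/C=C(/C)CC[C@H](C2C[Si](C)(C)O[C@H]2C/C=C(\C)C(=O)OC)[C@H]1C(=O)OCC=C | intermediate (not isolated)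
21 | prop-2-en-1-yl (1R,2R,5Z)-2-[(3S,5E)-1,3-dihydroxy-7-methoxy-6-methyl-7-oxohept-5-en-2-yl]-5-methyl-9-methylidenecyclonon-5-ene-1-carboxylate (epimers at C4, heptenyl C2) | C=C1CC/C=C(/C)CC[C@H](C(CO)[C@H](C/C=C(\C)C(=O)OC)O)[C@H]1C(=O)OCC=C | intermediate
22 | prop-2-en-1-yl (1S,4R,5R,9R)-4-[(3S,5E)-1,3-dihydroxy-7-methoxy-6-methyl-7-oxohept-5-en-2-yl]-1-methyl-6-methylidene-10-oxabicyclo[7.1.0]decane-5-carboxylate (epimers at heptenyl C2) | C=C1CC[C@H]2O[C@@]2(C)CC[C@H](C(CO)[C@H](C/C=C(\C)C(=O)OC)O)[C@H]1C(=O)OCC=C | intermediate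
23 | prop-2-en-1-yl (1S,4R,5R,9R)-4-[(3S,5E)-3-hydroxy-7-methoxy-6-methyl-1,7-dioxohept-5-en-2-yl]-1-methyl-6-methylidene-10-oxabicyclo[7.1.0]decane-5-carboxylate (epimers at heptenyl C2) | C=C1CC[C@H]2O[C@@]2(C)CC[C@H](C(C=O)[C@H](C/C=C(\C)C(=O)OC)O)[C@H]1C(=O)OCC=C | intermediate
24 | prop-2-en-1-yl (1S,4R,5R,9R)-4-[(3S,5E)-7-methoxy-6-methyl-1,7-dioxo-3-(triethylsilyloxy)hept-5-en-2-yl]-1-methyl-6-methylidene-10-oxabicyclo[7.1.0]decane-5-carboxylate (epimers at heptenyl C2) | C=C1CC[C@H]2O[C@@]2(C)CC[C@H](C(C=O)[C@H](C/C=C(\C)C(=O)OC)O[Si](CC)(CC)CC)[C@H]1C(=O)OCC=C | intermediate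
25 | (1S,4R,5R,9R)-4-[(3S,5E)-7-methoxy-6-methyl-1,7-dioxo-3-(triethylsilyloxy)hept-5-en-2-yl]-1-methyl-6-methylidene-10-oxabicyclo[7.1.0]decane-5-carboxylic acid (epimers at heptenyl C2) | C=C1CC[C@H]2O[C@@]2(C)CC[C@H](C(C=O)[C@H](C/C=C(\C)C(=O)OC)O[Si](CC)(CC)CC)[C@H]1C(=O)O | intermediate
26 | methyl (2E,5S)-5-[(4aS,7S,8R,11aR)-3-chloro-7,8-epoxy-7-methyl-11-methylidene-1-oxoperhydrocyclonona[c]pyran-4-yl]-2-methyl-5-(triethylsilyloxy)pent-2-enoate (3-chloro-3,4-dihydro form of 27, epimers at C3 and C4) | C=C1CC[C@H]2O[C@@]2(C)CC[C@@H]2C([C@H](C/C=C(\C)C(=O)OC)O[Si](CC)(CC)CC)C(Cl)OC(=O)[C@@H]12 | intermediate (not isolated)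
27 | methyl (2E,5S)-5-[(4aS,7S,8R,11aR)-7,8-epoxy-7-methyl-11-methylidene-1-oxo-1,4a,5,6,7,8,9,10,11,11a-decahydrocyclonona[c]pyran-4-yl]-2-methyl-5-(triethylsilyloxy)pent-2-enoate | C=C1CC[C@H]2O[C@@]2(C)CC[C@@H]2C([C@H](C/C=C(\C)C(=O)OC)O[Si](CC)(CC)CC)=COC(=O)[C@@H]12 | intermediate
28 | diisobutylaluminium (1R)-hemiacetal of 27 (C1–O–Al(iBu)2, otherwise as 29) | C=C1CC[C@H]2O[C@@]2(C)CC[C@@H]2C([C@H](C/C=C(\C)C(=O)OC)O[Si](CC)(CC)CC)=CO[C@H](O[Al](CC(C)C)CC(C)C)[C@@H]12 | intermediate (not isolated)
29 | methyl (2E,5S)-5-[(1R,4aS,7S,8R,11aR)-1-acetoxy-7,8-epoxy-7-methyl-11-methylidene-1,4a,5,6,7,8,9,10,11,11a-decahydrocyclonona[c]pyran-4-yl]-2-methyl-5-(triethylsilyloxy)pent-2-enoate | C=C1CC[C@H]2O[C@@]2(C)CC[C@@H]2C([C@H](C/C=C(\C)C(=O)OC)O[Si](CC)(CC)CC)=CO[C@H](OC(C)=O)[C@@H]12 | intermediate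
30 | methyl (2E,5S)-5-[(1R,4aS,7S,8R,11aR)-1-acetoxy-7,8-epoxy-7-methyl-11-methylidene-1,4a,5,6,7,8,9,10,11,11a-decahydrocyclonona[c]pyran-4-yl]-5-hydroxy-2-methylpent-2-enoate | C=C1CC[C@H]2O[C@@]2(C)CC[C@@H]2C([C@H](C/C=C(\C)C(=O)OC)O)=CO[C@H](OC(C)=O)[C@@H]12 | intermediate
31 | methyl (2E,5S)-5-acetoxy-5-[(1R,4aS,7S,8R,11aR)-1-acetoxy-7,8-epoxy-7-methyl-11-methylidene-1,4a,5,6,7,8,9,10,11,11a-decahydrocyclonona[c]pyran-4-yl]-2-methylpent-2-enoate | C=C1CC[C@H]2O[C@@]2(C)CC[C@@H]2C([C@H](C/C=C(\C)C(=O)OC)OC(C)=O)=CO[C@H](OC(C)=O)[C@@H]12 | target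

## Step count and least certain steps

Total step count: 17. Longest linear sequence: 16 (steps 1–6 and 8–17; step 7 is a one-step side branch).

**Step 2 (key step).** The cation may lose a proton from the ring carbon C10 instead of the methyl group, may be captured by fluoride or traces of water, or may give both C4a=C11a geometries. It is a discrete intermediate, and only the base and the alignment of the C–H bonds decide among these paths. Fallback: ionisation and elimination are separated. Setting out from 3, AgClO4 in aqueous acetone should capture the cation at its tertiary terminus and give (2Z,6Z)-2-bromo-1,6-dimethylcyclonona-2,6-dien-1-ol F1. Dehydration of this alcohol through its chlorosulfite (SOCl2, pyridine, low temperature) is an E2 process in which the rotating methyl group reaches the antiperiplanar arrangement more easily than the ring CH2, and it comes back to the route at 4.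

**Step 5.** The cuprate may attack the wrong face of C4a, or the proton may enter enolate 12 on the face that puts C1 cis to C4. In common rings a proton usually enters anti to the new β-branch, which would give the cis isomer. A mixture of alkene geometries in 9 would also erode the facial selectivity. Fallback: kinetic protonation is replaced by thermodynamic control. Setting out from the C11a epimer N-[(1S,2S,5Z)-2-(3,3-diethoxyprop-1-en-2-yl)-5-methyl-9-methylidenecyclonon-5-ene-1-carbonyl]-(1S)-2,10-camphorsultam F2 (or its mixture with 13), alcoholysis with lithium allyloxide in allyl alcohol under equilibrating conditions forms the ester and lets C11a settle toward the isomer with the two branches trans. This comes back to the route at 14. The equilibration must be stopped before the exocyclic alkene moves into conjugation.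

**Step 9.** The tethered silane may be delivered to the homoallylic enoate C14=C15 instead of C3=C4, or a platinum hydride may isomerise the exocyclic alkene. Fallback: setting out from 18, hydroxyl-directed epoxidation with VO(acac)2 and tBuOOH, which touches only the allylic C3=C4 bond, should give prop-2-en-1-yl (1R,2S,5Z)-2-{2-[(1S,3E)-1-hydroxy-5-methoxy-4-methyl-5-oxopent-3-en-1-yl]oxiran-2-yl}-5-methyl-9-methylidenecyclonon-5-ene-1-carboxylate F3. Reductive opening of this 2,2-disubstituted epoxide with Cp2TiCl (trivalent titanium, from Cp2TiCl2 and Zn) and 1,4-cyclohexadiene gives the primary alcohol by way of the tertiary C4 radical and comes back to the route at 21.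

**Step 10.** Facial selectivity may be poor if the conformation of the nine-membered ring opposes the chiral ketone, and the hindered ring alkene may react slowly. Fallback: the oxygen is brought in by a halohydrin route, in which the electrophile takes the face an epoxidising agent would take and the oxygen ends on the other. Setting out from 21, N-bromosuccinimide in aqueous THF should give the bromohydrin prop-2-en-1-yl (1R,2R,5S,6S)-6-bromo-2-[(3S,5E)-1,3-dihydroxy-7-methoxy-6-methyl-7-oxohept-5-en-2-yl]-5-hydroxy-5-methyl-9-methylidenecyclononane-1-carboxylate F4, with water opening the bromonium ion at the tertiary C7. Cs2CO3 in MeCN closes it with inversion at C8 and comes back to the route at 22.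

**Step 14.** Activation of the acid beside an amine base may epimerise C11a through a ketene or enol, the silyloxy group may be lost by β-elimination, or chloride may open the epoxide. Fallback: ring B is closed before the epoxide exists and under the classical acylative conditions. Setting out from 21 with step 10 omitted, the conditions of steps 11–13 give the des-epoxy hydroxy aldehyde F5, its triethylsilyl ether F6 and the des-epoxy formyl acid F7. Ac2O with NaOAc at 80 °C closes the acid to the des-epoxy enol lactone F8. mCPBA with NaHCO3 then epoxidises C7=C8, the most electron-rich alkene of the rigid bicycle, and comes back to the route at 27; the face is then under substrate control.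

**Step 15.** The methyl enoate may be over-reduced, the aluminium hemiacetal may collapse to the ring-opened dialdehyde, or the wrong anomer may be acetylated. Fallback: a two-stage route under equilibrating conditions. Setting out from 27, one equivalent of iBu2AlH at −78 °C and aqueous work-up should give the lactol methyl (2E,5S)-5-[(4aS,7S,8R,11aR)-7,8-epoxy-1-hydroxy-7-methyl-11-methylidene-1,4a,5,6,7,8,9,10,11,11a-decahydrocyclonona[c]pyran-4-yl]-2-methyl-5-(triethylsilyloxy)pent-2-enoate F9, which is configurationally mobile at C1. Acetylation with Ac2O and pyridine at low temperature takes the more nucleophilic equatorial hydroxyl and comes back to the route at 29.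

## Further compounds

F1 | step 2 | (2Z,6Z)-2-bromo-1,6-dimethylcyclonona-2,6-dien-1-ol (racemic) | CC1(O)CC/C=C(/C)CC/C=C1\Br
F2 | step 5 | N-[(1S,2S,5Z)-2-(3,3-diethoxyprop-1-en-2-yl)-5-methyl-9-methylidenecyclonon-5-ene-1-carbonyl]-(1S)-2,10-camphorsultam | C=C1CC/C=C(/C)CC[C@H](C(=C)C(OCC)OCC)[C@@H]1C(=O)N1[C@@H]2C[C@H]3CC[C@]2(CS1(=O)=O)C3(C)C
F3 | step 9 | prop-2-en-1-yl (1R,2S,5Z)-2-{2-[(1S,3E)-1-hydroxy-5-methoxy-4-methyl-5-oxopent-3-en-1-yl]oxiran-2-yl}-5-methyl-9-methylidenecyclonon-5-ene-1-carboxylate (epimers at the oxirane carbon C4) | C=C1CC/C=C(/C)CC[C@H](C2(CO2)[C@H](C/C=C(\C)C(=O)OC)O)[C@H]1C(=O)OCC=C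
F4 | step 10 | prop-2-en-1-yl (1R,2R,5S,6S)-6-bromo-2-[(3S,5E)-1,3-dihydroxy-7-methoxy-6-methyl-7-oxohept-5-en-2-yl]-5-hydroxy-5-methyl-9-methylidenecyclononane-1-carboxylate | C=C1CC[C@H](Br)[C@@](C)(O)CC[C@H](C(CO)[C@H](C/C=C(\C)C(=O)OC)O)[C@H]1C(=O)OCC=C
F5 | step 14 | prop-2-en-1-yl (1R,2R,5Z)-2-[(3S,5E)-3-hydroxy-7-methoxy-6-methyl-1,7-dioxohept-5-en-2-yl]-5-methyl-9-methylidenecyclonon-5-ene-1-carboxylate | C=C1CC/C=C(/C)CC[C@H](C(C=O)[C@H](C/C=C(\C)C(=O)OC)O)[C@H]1C(=O)OCC=C
F6 | step 14 | prop-2-en-1-yl (1R,2R,5Z)-2-[(3S,5E)-7-methoxy-6-methyl-1,7-dioxo-3-(triethylsilyloxy)hept-5-en-2-yl]-5-methyl-9-methylidenecyclonon-5-ene-1-carboxylate | C=C1CC/C=C(/C)CC[C@H](C(C=O)[C@H](C/C=C(\C)C(=O)OC)O[Si](CC)(CC)CC)[C@H]1C(=O)OCC=C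
F7 | step 14 | (1R,2R,5Z)-2-[(3S,5E)-7-methoxy-6-methyl-1,7-dioxo-3-(triethylsilyloxy)hept-5-en-2-yl]-5-methyl-9-methylidenecyclonon-5-ene-1-carboxylic acid | C=C1CC/C=C(/C)CC[C@H](C(C=O)[C@H](C/C=C(\C)C(=O)OC)O[Si](CC)(CC)CC)[C@H]1C(=O)O
F8 | step 14 | methyl (2E,5S)-2-methyl-5-[(4aS,7Z,11aR)-7-methyl-11-methylidene-1-oxo-1,4a,5,6,9,10,11,11a-octahydrocyclonona[c]pyran-4-yl]-5-(triethylsilyloxy)pent-2-enoate | C=C1CC/C=C(/C)CC[C@@H]2C([C@H](C/C=C(\C)C(=O)OC)O[Si](CC)(CC)CC)=COC(=O)[C@@H]12
F9 | step 15 | methyl (2E,5S)-5-[(4aS,7S,8R,11aR)-7,8-epoxy-1-hydroxy-7-methyl-11-methylidene-1,4a,5,6,7,8,9,10,11,11a-decahydrocyclonona[c]pyran-4-yl]-2-methyl-5-(triethylsilyloxy)pent-2-enoate (both C1 anomers) | C=C1CC[C@H]2O[C@@]2(C)CC[C@@H]2C([C@H](C/C=C(\C)C(=O)OC)O[Si](CC)(CC)CC)=COC(O)[C@@H]12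
A1 | alternative 1 | methyl (2S,3S,4S)-4-[(3Z)-5-acetoxy-3-methylpent-3-en-1-yl]-2-methoxy-3-(2-methyl-1,3-dioxolan-2-yl)-3,4-dihydro-2H-pyran-5-carboxylate | CC(=O)OC/C=C(/C)CC[C@@H]2C(C(=O)OC)=CO[C@H](OC)[C@H]2C1(C)OCCO1
A2 | alternative 2 | methyl (1S,4aS,7Z,11aR)-1-methoxy-7-methyl-11-methylidene-1,4a,5,6,9,10,11,11a-octahydrocyclonona[c]pyran-4-carboxylate | C=C1CC/C=C(/C)CC[C@@H]2C(C(=O)OC)=CO[C@H](OC)[C@@H]12
A3 | alternative 3 | methyl (2E,5S,6Z)-7-acetoxy-5-[(tert-butyldimethylsilyl)oxy]-6-[(1S,4Z,9R)-9-(dimethoxymethyl)-4-methyl-8-methylidenecyclonon-4-en-1-yl]-2-methylhepta-2,6-dienoate | C=C1CC/C=C(/C)CC[C@H](/C(=C/OC(C)=O)[C@H](C/C=C(\C)C(=O)OC)O[Si](C)(C)C(C)(C)C)[C@H]1C(OC)OC
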